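**Assumption (one line):** (−)-MIB-catalysed vinyl addition gives the (S)-alcohol, and the 3,4-trans ketone is the thermodynamic epimer at C-4.

## Retrosynthetic overview
- The target comes from the 3,4-cis keto-alcohol by C-4 epimerisation and phenol deprotection. That keto-alcohol comes from an aryllithium opening a cis-fused furo[3,4-c]furanone lactone, whose carbonyl carbon becomes the ArC=O carbon.
- The lactone comes from radical hydroxymethylation of a 2-aryl-2,5-dihydrofuran-3-carboxylate. •CH2OH from MeOH adds to C-3 anti to the C-2 aryl group and sets the 2,3-trans relationship. The cis hydroxy-ester then closes to the lactone.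
- The dihydrofuran comes from ring-closing metathesis of the allyl ether of (S)-1-aryl-allyl alcohol with methyl 2-(bromomethyl)acrylate.
- Ring order: the two aryl rings are built from 4-bromophenol, then the dihydrofuran by RCM, then the lactone ring by lactonisation, then the lactone is opened by ArLi.

## Route

**Step 1**
Reactants: 1 (4-bromophenol)
Product: 2 (4-bromo-2,6-diiodophenol)
Conditions: NIS (2.2 equiv), cat. TsOH, MeCN, rt
Reagents that add atoms: N-iodosuccinimide, O=C1CCC(=O)N1I
Why: Electrophilic iodination goes at both free ortho positions because para is blocked. The ortho C–I bonds are the better leaving groups for the copper step that follows.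

**Step 2**
Reactants: 2
Product: 3 (4-bromo-2,6-dimethoxyphenol)
Conditions: NaOMe (4 equiv), CuI (20 mol %), MeOH/DMF, 100 °C
Reagents that add atoms: sodium methoxide, C[O-].[Na+]
Why: Ullmann-type Cu-catalysed methoxylation, as in the 5-bromovanillin to syringaldehyde conversion. The phenoxide-directed, weaker ortho C–I bonds react in preference to the para C–Br bond.

**Step 3**
Reactants: 3
Product: 4 (aryl bromide, phenol protected as TBS ether)
Conditions: TBSCl, imidazole, DMF, rt
Reagents that add atoms: TBSCl, CC(C)(C)[Si](C)(C)Cl
Why: Silyl protection of the phenol keeps it inert to organolithium, organozinc and radical conditions. It is removed by fluoride at the end.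

**Step 4**
Reactants: 4
Product: 5 (4-TBSO-3,5-dimethoxybenzaldehyde)
Conditions: n-BuLi, THF, −78 °C; then DMF; NH4Cl work-up
Reagents that add atoms: DMF, CN(C)C=O
Why: Li–Br exchange followed by Bouveault formylation.

**Step 5**
Reactants: 5
Product: 6 ((S)-1-aryl-prop-2-en-1-ol)
Conditions: Zn(CH=CH2)2 (from vinylMgBr and ZnCl2), (−)-MIB (10 mol %), PhMe, 0 °C
Reagents that add atoms: vinylmagnesium bromide, C=C[Mg]Br (delivers CH2=CH)
Why: Amino-isoborneol-catalysed enantioselective organozinc addition to the aldehyde sets the C-2 benzylic stereocentre (S). This is the only stereocentre that must be fixed irreversibly by a chiral reagent.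

**Step 6**
Reactants: 6, 7 (methyl 2-(bromomethyl)acrylate)
Product: 8 (allyl ether diene)
Conditions: NaH (1.2 equiv), THF, 0 °C to rt
Reagents that add atoms: none
Why: Williamson etherification of the secondary alkoxide. SN2 and SN2′ attack on the bromomethylacrylate give the same product, and the carbinol centre is untouched.

**Step 7**
Reactants: 8
Product: 9 (methyl (5S)-5-aryl-2,5-dihydrofuran-3-carboxylate)
Conditions: Grubbs II (5 mol %), CH2Cl2 (0.02 M), 40 °C
Reagents that add atoms: none
Why: Ring-closing metathesis of the vinyl and 2-substituted-acrylate alkenes gives the trisubstituted dihydrofuran enoate and loses ethylene. The C-2 stereocentre is retained.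

**Step 8**
Reactants: 9, 10 (methanol)
Product: 11 (cis-fused lactone, (3aR,4S,6aR)-4-aryl-tetrahydro-1H-furo[3,4-c]furan-1-one)
Conditions: [Ir(dF(CF3)ppy)2(dtbbpy)]PF6 (1 mol %), quinuclidine (20 mol %), MeOH (20 equiv), MeCN, blue LEDs, rt; evaporate; DBU (0.2 equiv), PhMe, 50 °C
Reagents that add atoms: none
Why: Proposed new method: the excited Ir catalyst oxidises quinuclidine, and the radical cation abstracts an H atom from MeOH to give •CH2OH.
- This nucleophilic radical adds to the β-carbon (C-3) of the enoate, anti to the adjacent C-2 aryl group. That gives the 2,3-trans relationship by 1,2-induction in the five-membered ring.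
- The α-ester radical is reduced to the enolate and protonated. DBU equilibrates the ester α-centre, and only the cis hydroxy-ester can lactonise, so all material funnels into 11.
- The closest known reactions are photoredox/HAT α-C–H alkylation of alcohols with Michael acceptors and decatungstate hydroxymethylation of enoates to γ-lactones. The new features are the trisubstituted 2-aryl-dihydrofuran acceptor and the use of the C-2 centre to control the new centre.

**Step 9**
Reactants: 11, 4 (as ArLi)
Product: 12 (3,4-cis keto-alcohol with both phenols as TBS ethers, (2S,3R,4R))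
Conditions: 4 + t-BuLi (2 equiv), THF, −78 °C; add 11, −78 °C, 1 h; NH4Cl
Reagents that add atoms: none (the aryl group comes from reactant 4)
Why: Aryllithium adds once to the lactone carbonyl to give a stable tetrahedral hemiketalate at −78 °C, as in standard lactone-to-lactol chemistry. On work-up it gives the aryl ketone and the free primary CH2OH; the product may sit partly as the bicyclic lactol. The C-2 and C-3 centres are untouched.

**Step 10**
Reactants: 12
Product: 13 (3,4-trans keto-alcohol, bis-TBS, (2S,3R,4S))
Conditions: DBU (0.3 equiv), CH2Cl2 or PhMe, 40 °C, 12 h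
Reagents that add atoms: none
Why: Enolisation at C-4, the only acidic and epimerisable centre, converts the 3,4-cis isomer to the thermodynamically preferred 3,4-trans isomer. This is done before desilylation because a para-phenoxide would suppress enolisation.

**Step 11**
Reactants: 13
Product: 14 (target)
Conditions: TBAF (3 equiv), AcOH (3 equiv), THF, 0 °C to rt
Reagents that add atoms: none
Why: Buffered fluoride cleaves both aryl silyl ethers. The benzylic THF ether, the ketone and the primary alcohol survive, and no stereocentre is touched.

## Compound list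
1 | 4-bromophenol | Oc1ccc(Br)cc1 | starting material
2 | 4-bromo-2,6-diiodophenol | Oc1c(I)cc(Br)cc1I | intermediate
3 | 4-bromo-2,6-dimethoxyphenol | COc1cc(Br)cc(OC)c1O | intermediate
4 | (4-bromo-2,6-dimethoxyphenoxy)(tert-butyl)dimethylsilane | COc1cc(Br)cc(OC)c1O[Si](C)(C)C(C)(C)C | intermediate
5 | 4-(TBSO)-3,5-dimethoxybenzaldehyde | COc1cc(C=O)cc(OC)c1O[Si](C)(C)C(C)(C)C | intermediate
6 | (S)-1-[4-(TBSO)-3,5-dimethoxyphenyl]prop-2-en-1-ol | C=C[C@H](O)c1cc(OC)c(O[Si](C)(C)C(C)(C)C)c(OC)c1 | intermediate
7 | methyl 2-(bromomethyl)acrylate | C=C(CBr)C(=O)OC | starting material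
8 | methyl 2-({[(S)-1-aryl-allyl]oxy}methyl)acrylate | C=C[C@H](OCC(=C)C(=O)OC)c1cc(OC)c(O[Si](C)(C)C(C)(C)C)c(OC)c1 | intermediate
9 | methyl (5S)-5-[4-(TBSO)-3,5-dimethoxyphenyl]-2,5-dihydrofuran-3-carboxylate | COC(=O)C1=C[C@@H](c2cc(OC)c(O[Si](C)(C)C(C)(C)C)c(OC)c2)OC1 | intermediate
10 | methanol | CO | starting material
11 | (3aR,4S,6aR)-4-aryl-tetrahydro-1H-furo[3,4-c]furan-1-one (aryl = 4-TBSO-3,5-dimethoxyphenyl) | O=C1OC[C@@H]2[C@@H](c3cc(OC)c(O[Si](C)(C)C(C)(C)C)c(OC)c3)OC[C@H]12 | intermediate
12 | (2S,3R,4R)-cis keto-alcohol, bis-TBS | COc1cc(C(=O)[C@H]2CO[C@H](c3cc(OC)c(O[Si](C)(C)C(C)(C)C)c(OC)c3)[C@H]2CO)cc(OC)c1O[Si](C)(C)C(C)(C)C | intermediate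
13 | (2S,3R,4S)-trans keto-alcohol, bis-TBS | COc1cc(C(=O)[C@@H]2CO[C@H](c3cc(OC)c(O[Si](C)(C)C(C)(C)C)c(OC)c3)[C@H]2CO)cc(OC)c1O[Si](C)(C)C(C)(C)C | intermediate
14 | (4-hydroxy-3,5-dimethoxyphenyl)[(2S,3R,4S)-2-(4-hydroxy-3,5-dimethoxyphenyl)-3-(hydroxymethyl)oxolan-4-yl]methanone | COc1cc(C(=O)[C@@H]2CO[C@H](c3cc(OC)c(O)c(OC)c3)[C@H]2CO)cc(OC)c1O | target

**Total steps:** 11. **Longest linear sequence:** 11 (1→2→3→4→5→6→8→9→11→12→13→14 in compound numbers; the aryl bromide 4 also feeds step 9 in parallel).

## Three steps most likely to fail
1. **Step 8 (photoredox hydroxymethylation).** Problems could be low conversion, HAT at the very weak C-2 benzylic/allylic C–H causing racemisation, or poor facial selectivity.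
   - Fallback: Cu-catalysed conjugate addition of (iPrO)Me2SiCH2MgCl to enoate 9, anti to the aryl group, then Tamao–Fleming oxidation (H2O2, KF, KHCO3) and lactonisation to 11.
2. **Step 5 (catalytic asymmetric vinylation).** Enantioselectivity with this electron-rich aldehyde and a vinylzinc reagent is not guaranteed.
   - Fallback: racemic addition of vinylMgBr to 5, then CAL-B/vinyl acetate kinetic resolution (or Sharpless kinetic resolution) to isolate (S)-6.
3. **Step 10 (C-4 epimerisation).** DBU could cause retro-oxa-Michael ring opening of the β-alkoxy ketone, and the equilibrium might not favour trans enough.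
   - Fallback: open lactone 11 with NaOMe/MeOH and epimerise at the hydroxy-ester stage, where the trans isomer cannot relactonise. Then TBS-protect the primary OH, convert the ester to the Weinreb amide, add ArLi and remove the silyl groups.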